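**Assumption:** Locants C1–C15 are the germacranolide positions of the target (C6 lactone carbinol, C7 ring-fusion carbon, C8 ester carbinol, C10 tertiary carbinol, C11–C13 methylene-lactone carbons). CIP descriptors in a name are those of the compound named.

## Retrosynthetic overview

1. Last operations: C10 desilylation and oxidation of a C3 carbinol; the ten-membered carbocycle is closed last, at C3–C4, by intramolecular Ni/Cr coupling of a Z-vinyl iodide with an E-enal.
2. The cis-fused α-methylene-γ-lactone is closed before that, by the C6 hydroxyl onto the acrylate ester after PMB removal; the C8 ester comes from (S)-2-methylbutanoic anhydride.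
3. Key disconnection C7–C8: indium-mediated 2-(methoxycarbonyl)allylation joining a seven-carbon West aldehyde (C1–C3, C8–C10, C14) with an eight-carbon East allylic bromide (C4–C7, C11–C13, C15); it sets C7 and C8.
4. West: Sharpless epoxidation of an enynol (sets C10), hydride opening, hydroxymethylation, E-reduction. East: (S)-but-3-ene-1,2-diol (C6), Zhao–Wittig Z-iodoalkene, Baylis–Hillman reaction, SN2′ bromination.
5. Ring order: γ-lactone first, then the cyclodecadiene.

## Route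

**West fragment**

Step 1
Reactants: 1 (2E)-3-methylpent-2-en-4-yn-1-ol
Product: 2 [(2S,3S)-3-ethynyl-3-methyloxiran-2-yl]methanol
Conditions: Ti(OiPr)4 (10 mol%), L-(+)-diethyl tartrate (12 mol%), t-BuOOH, 4 Å MS, CH2Cl2, −20 °C
Reagents that add atoms: tert-butyl hydroperoxide, CC(C)(C)OO
Why: Sharpless asymmetric epoxidation; the L-tartrate/titanium catalyst delivers oxygen to one face of the allylic alcohol and so fixes the quaternary carbon that becomes C10.

Step 2
Reactants: 2 [(2S,3S)-3-ethynyl-3-methyloxiran-2-yl]methanol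
Product: 3 (3R)-3-methylpent-4-yne-1,3-diol
Conditions: NaAlH2(OCH2CH2OMe)2, THF, −20 → 0 °C
Reagents that add atoms: none
Why: Hydroxyl-directed reductive opening of a 2,3-epoxy alcohol; hydride is delivered from the aluminium alkoxide to C2, so the quaternary C–O bond (C10) is untouched.

Step 3
Reactants: 3 (3R)-3-methylpent-4-yne-1,3-diol
Product: 4 (3R)-3-methyl-1,3-bis(triethylsilyloxy)pent-4-yne
Conditions: Et3SiOTf (2.4 equiv), 2,6-lutidine, CH2Cl2, −78 → 0 °C
Reagents that add atoms: triethylsilyl trifluoromethanesulfonate, CC[Si](CC)(CC)OS(=O)(=O)C(F)(F)F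
Why: Silyl ether formation; the triflate is reactive enough to silylate the tertiary propargylic hydroxyl as well as the primary one.

Step 4
Reactants: 4 (3R)-3-methyl-1,3-bis(triethylsilyloxy)pent-4-yne
Product: 6 (4R)-4-methyl-4,6-bis(triethylsilyloxy)hex-2-yn-1-ol, via lithium acetylide 5 (not isolated)
Conditions: n-BuLi, THF, −78 °C; (CH2O)n, −78 °C → rt; H2O
Reagents that add atoms: formaldehyde (as paraformaldehyde), C=O
Why: Alkynyllithium addition to formaldehyde (hydroxymethylation) adds C3 without touching the stereocentre.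

Step 5
Reactants: 6 (4R)-4-methyl-4,6-bis(triethylsilyloxy)hex-2-yn-1-ol
Product: 7 (2E,4R)-4-methyl-4,6-bis(triethylsilyloxy)hex-2-en-1-ol
Conditions: NaAlH2(OCH2CH2OMe)2, THF, 0 °C → rt
Reagents that add atoms: none
Why: Alkoxide-directed trans-hydroalumination of the propargylic alcohol followed by protonolysis gives only the E-alkene (C1=C2).

Step 6
Reactants: 7 (2E,4R)-4-methyl-4,6-bis(triethylsilyloxy)hex-2-en-1-ol
Product: 8 1-methoxy-4-({[(2E,4R)-4-methyl-4,6-bis(triethylsilyloxy)hex-2-en-1-yl]oxy}methyl)benzene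
Conditions: NaH, 4-MeOC6H4CH2Cl, Bu4NI (cat.), THF/DMF, 0 °C → rt
Reagents that add atoms: 4-methoxybenzyl chloride, COc1ccc(CCl)cc1
Why: Williamson etherification of the only free (primary allylic) hydroxyl.

Step 7
Reactants: 8 1-methoxy-4-({[(2E,4R)-4-methyl-4,6-bis(triethylsilyloxy)hex-2-en-1-yl]oxy}methyl)benzene
Product: 9 (3R,4E)-6-[(4-methoxyphenyl)methoxy]-3-methyl-3-(triethylsilyloxy)hex-4-enal
Conditions: (COCl)2, DMSO, CH2Cl2, −78 → −40 °C; Et3N, → 0 °C
Reagents that add atoms: none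
Why: Swern oxidation run directly on the silyl ether: activated DMSO cleaves and oxidises only the unhindered primary triethylsilyl ether, while the tertiary silyl ether and the PMB ether survive.

**East fragment**

Step 8
Reactants: 10 (2S)-but-3-ene-1,2-diol
Product: 11 (4S)-4-ethenyl-2-(4-methoxyphenyl)-1,3-dioxolane
Conditions: 4-MeOC6H4CH(OMe)2, PPTS (cat.), CH2Cl2, rt
Reagents that add atoms: 4-methoxybenzaldehyde dimethyl acetal, COc1ccc(C(OC)OC)cc1
Why: Acid-catalysed transacetalisation; the chiral-pool carbinol (future C6) is not touched and the acetal-carbon epimers converge later.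

Step 9
Reactants: 11 (4S)-4-ethenyl-2-(4-methoxyphenyl)-1,3-dioxolane
Product: 13 (4R)-2-(4-methoxyphenyl)-1,3-dioxolane-4-carbaldehyde, via vicinal diol 12 (not isolated)
Conditions: OsO4 (2 mol%), NaIO4, 2,6-lutidine, dioxane/H2O, rt
Reagents that add atoms: osmium tetroxide (oxygen transfer, catalytic), O=[Os](=O)(=O)=O; sodium periodate (terminal oxidant), [Na+].[O-]I(=O)(=O)=O
Why: Lemieux–Johnson cleavage (dihydroxylation then periodate glycol cleavage); the lutidine buffer keeps the acetal and the α-stereocentre intact, whereas ozone would attack the benzylidene acetal.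

Step 10
Reactants: 13 (4R)-2-(4-methoxyphenyl)-1,3-dioxolane-4-carbaldehyde
Product: 14 (4S)-4-[(1Z)-2-iodoprop-1-en-1-yl]-2-(4-methoxyphenyl)-1,3-dioxolane
Conditions: EtPPh3I, n-BuLi, THF, 0 °C; I2, −78 °C; NaN(SiMe3)2, −20 °C; then 13, −78 °C
Reagents that add atoms: ethyltriphenylphosphonium iodide, CC[P+](c1ccccc1)(c1ccccc1)c1ccccc1.[I-]; iodine, II
Why: Zhao (Stork–Zhao type) α-iodoalkylidene Wittig olefination; the non-stabilised iodo ylide gives the Z-iodoalkene (iodine cis to C6) under kinetic control at −78 °C, where the α-alkoxy aldehyde does not epimerise.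

Step 11
Reactants: 14 (4S)-4-[(1Z)-2-iodoprop-1-en-1-yl]-2-(4-methoxyphenyl)-1,3-dioxolane
Product: 15 (2S,3Z)-4-iodo-2-[(4-methoxyphenyl)methoxy]pent-3-en-1-ol
Conditions: i-Bu2AlH (3 equiv), CH2Cl2, −78 → 0 °C
Reagents that add atoms: none
Why: Regioselective reductive opening of the p-methoxybenzylidene acetal; the aluminium hydride binds the less hindered primary oxygen, so the PMB group ends on the secondary C6 oxygen.

Step 12
Reactants: 15 (2S,3Z)-4-iodo-2-[(4-methoxyphenyl)methoxy]pent-3-en-1-ol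
Product: 16 (2S,3Z)-4-iodo-2-[(4-methoxyphenyl)methoxy]pent-3-enal
Conditions: Dess–Martin periodinane, NaHCO3, CH2Cl2, 0 °C (used crude)
Reagents that add atoms: none
Why: Dess–Martin oxidation under buffered, non-basic conditions gives the epimerisable α-alkoxy aldehyde without loss of configuration at C6.

Step 13
Reactants: 16 (2S,3Z)-4-iodo-2-[(4-methoxyphenyl)methoxy]pent-3-enal; 17 methyl acrylate
Product: 18 methyl (4S,5Z)-3-hydroxy-6-iodo-4-[(4-methoxyphenyl)methoxy]-2-methylidenehept-5-enoate (both C3 epimers)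
Conditions: 17 (10 equiv, neat), DABCO (1 equiv), MeOH (cat.), rt
Reagents that add atoms: none
Why: Morita–Baylis–Hillman reaction; the α-alkoxy aldehyde is an activated acceptor, and the new carbinol centre is removed in the next step, so its configuration is irrelevant.

Step 14
Reactants: 18 methyl (4S,5Z)-3-hydroxy-6-iodo-4-[(4-methoxyphenyl)methoxy]-2-methylidenehept-5-enoate
Product: 19 methyl (2Z,4R,5Z)-2-(bromomethyl)-6-iodo-4-[(4-methoxyphenyl)methoxy]hepta-2,5-dienoate
Conditions: NBS, Me2S, CH2Cl2, 0 °C → rt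
Reagents that add atoms: N-bromosuccinimide, O=C1CCC(=O)N1Br
Why: Corey–Kim-type activation of the allylic alcohol and SN2′ attack of bromide give the thermodynamically preferred (Z)-2-(bromomethyl)enoate (C6 cis to CH2Br).

**Side chain**

Step 15
Reactants: 20 (2S)-2-methylbutanoic acid (two molecules are consumed per molecule of anhydride)
Product: 21 (2S)-2-methylbutanoic anhydride
Conditions: 20 (2.0 equiv), DCC (1.0 equiv), CH2Cl2, 0 °C → rt; filter
Reagents that add atoms: (2S)-2-methylbutanoic acid (the second molecule of 20, which supplies the second acyl group), CC[C@H](C)C(=O)O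
Why: Carbodiimide dehydration: the O-acylisourea formed from one molecule of acid is acylated by a second molecule of acid to give the symmetric anhydride and the urea; this acyl donor avoids the ketene (racemisation) pathway of an acid chloride.

**Union and endgame**

Step 16
Reactants: 9 (3R,4E)-6-[(4-methoxyphenyl)methoxy]-3-methyl-3-(triethylsilyloxy)hex-4-enal; 19 methyl (2Z,4R,5Z)-2-(bromomethyl)-6-iodo-4-[(4-methoxyphenyl)methoxy]hepta-2,5-dienoate
Product: 23 methyl (3R,4R,6R,7E)-4-hydroxy-3-[(1R,2Z)-3-iodo-1-[(4-methoxyphenyl)methoxy]but-2-en-1-yl]-9-[(4-methoxyphenyl)methoxy]-6-methyl-2-methylidene-6-(triethylsilyloxy)non-7-enoate, via allylindium dibromide 22 (not isolated)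
Conditions: In powder (1.5 equiv), THF/H2O 1:1, rt
Reagents that add atoms: none
Why: Barbier-type indium 2-(alkoxycarbonyl)allylation: the (Z)-allylindium reacts at its γ-carbon through a chair transition state, which makes C7/C8 syn, and the aldehyde is delivered to the alkene face syn to the C6 ether oxygen (C6–H eclipsing the alkene to avoid 1,3-allylic strain, oxygen bound to indium, bulky iodoalkenyl group anti), which sets C7 relative to C6.

Step 17
Reactants: 23 (the C8 alcohol from step 16); 21 (2S)-2-methylbutanoic anhydride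
Product: 24 methyl (3R,4R,6R,7E)-3-[(1R,2Z)-3-iodo-1-[(4-methoxyphenyl)methoxy]but-2-en-1-yl]-9-[(4-methoxyphenyl)methoxy]-6-methyl-4-{[(2S)-2-methylbutanoyl]oxy}-2-methylidene-6-(triethylsilyloxy)non-7-enoate
Conditions: 21 (2 equiv), DMAP (0.2 equiv), Et3N, CH2Cl2, 0 °C → rt
Reagents that add atoms: none
Why: DMAP-catalysed acylation of the only free hydroxyl, with retention at C8 and no epimerisation of the acyl α-centre at this temperature.

Step 18
Reactants: 24 (the C8 ester from step 17)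
Product: 26 (1R,3R,4E)-6-hydroxy-1-[(2R,3R)-2-[(1Z)-2-iodoprop-1-en-1-yl]-4-methylidene-5-oxooxolan-3-yl]-3-methyl-3-(triethylsilyloxy)hex-4-en-1-yl (2S)-2-methylbutanoate, via unlactonised diol ester 25 (not isolated)
Conditions: DDQ (2.5 equiv), CH2Cl2/aq. NaH2PO4–Na2HPO4 (pH 7), 0 °C → rt; then PPTS (cat.), CH2Cl2, rt
Reagents that add atoms: none
Why: Oxidative cleavage of both PMB ethers followed by acid-catalysed lactonisation of the C6 hydroxyl onto the methyl acrylate; retention at C6 and C7 gives the cis-fused α-methylene-γ-lactone.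

Step 19
Reactants: 26 (the hydroxy lactone from step 18)
Product: 27 (1R,3R,4E)-1-[(2R,3R)-2-[(1Z)-2-iodoprop-1-en-1-yl]-4-methylidene-5-oxooxolan-3-yl]-3-methyl-6-oxo-3-(triethylsilyloxy)hex-4-en-1-yl (2S)-2-methylbutanoate
Conditions: MnO2 (20 equiv), CH2Cl2, rt
Reagents that add atoms: none
Why: Chemoselective allylic oxidation of the primary allylic alcohol to the E-enal (C3).

Step 20
Reactants: 27 (the iodo enal from step 19)
Product: 29 (3aR,4R,6R,7E,10Z,11aS)-9-hydroxy-6,10-dimethyl-3-methylidene-2-oxo-6-(triethylsilyloxy)-2,3,3a,4,5,6,9,11a-octahydrocyclodeca[b]furan-4-yl (2S)-2-methylbutanoate (both C9 epimers), via alkenylchromium dichloride 28 (not isolated)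
Conditions: CrCl2 (8 equiv), NiCl2 (2 mol%), DMSO, rt, 0.002 M, slow addition
Reagents that add atoms: none
Why: Intramolecular Nozaki–Hiyama–Kishi coupling (oxidative addition to zerovalent nickel, transmetalation to trivalent chromium, 1,2-addition to the enal) closes the ten-membered ring with retention of the Z-iodoalkene geometry; the new C3 carbinol is a mixture that is oxidised away next.

Step 21
Reactants: 29 (the macrocyclic alcohol from step 20)
Product: 30 (3aR,4R,6R,7E,10Z,11aS)-6,10-dimethyl-3-methylidene-2,9-dioxo-6-(triethylsilyloxy)-2,3,3a,4,5,6,9,11a-octahydrocyclodeca[b]furan-4-yl (2S)-2-methylbutanoate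
Conditions: Dess–Martin periodinane, NaHCO3, CH2Cl2, 0 °C → rt
Reagents that add atoms: none
Why: Dess–Martin oxidation of the doubly allylic alcohol gives the cross-conjugated dienone without touching the alkene geometries or the stereocentres.

Step 22
Reactants: 30 (the silyl-protected dienone from step 21)
Product: 31 (3aR,4R,6R,7E,10Z,11aS)-6-hydroxy-6,10-dimethyl-3-methylidene-2,9-dioxo-2,3,3a,4,5,6,9,11a-octahydrocyclodeca[b]furan-4-yl (2S)-2-methylbutanoate
Conditions: HF·pyridine, pyridine/THF, 0 °C → rt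
Reagents that add atoms: none
Why: Fluoride-mediated desilylation frees the tertiary C10 hydroxyl under buffered conditions that spare the methylene lactone, the dienone and the ester.

## Compound list

1 | (2E)-3-methylpent-2-en-4-yn-1-ol | C#C/C(C)=C/CO | starting material
2 | [(2S,3S)-3-ethynyl-3-methyloxiran-2-yl]methanol | C#C[C@]1(C)O[C@H]1CO | intermediate
3 | (3R)-3-methylpent-4-yne-1,3-diol | C#C[C@](C)(O)CCO | intermediate
4 | (3R)-3-methyl-1,3-bis(triethylsilyloxy)pent-4-yne | C#C[C@](C)(O[Si](CC)(CC)CC)CCO[Si](CC)(CC)CC | intermediate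
5 | [(3R)-3-methyl-3,5-bis(triethylsilyloxy)pent-1-yn-1-yl]lithium | [Li]C#C[C@](C)(O[Si](CC)(CC)CC)CCO[Si](CC)(CC)CC | intermediate
6 | (4R)-4-methyl-4,6-bis(triethylsilyloxy)hex-2-yn-1-ol | OCC#C[C@](C)(O[Si](CC)(CC)CC)CCO[Si](CC)(CC)CC | intermediate
7 | (2E,4R)-4-methyl-4,6-bis(triethylsilyloxy)hex-2-en-1-ol | OC/C=C/[C@](C)(O[Si](CC)(CC)CC)CCO[Si](CC)(CC)CC | intermediate
8 | 1-methoxy-4-({[(2E,4R)-4-methyl-4,6-bis(triethylsilyloxy)hex-2-en-1-yl]oxy}methyl)benzene | COc1ccc(COC/C=C/[C@](C)(O[Si](CC)(CC)CC)CCO[Si](CC)(CC)CC)cc1 | intermediate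
9 | (3R,4E)-6-[(4-methoxyphenyl)methoxy]-3-methyl-3-(triethylsilyloxy)hex-4-enal (West fragment) | COc1ccc(COC/C=C/[C@](C)(O[Si](CC)(CC)CC)CC=O)cc1 | intermediate
10 | (2S)-but-3-ene-1,2-diol | OC[C@@H](O)C=C | starting material
11 | (4S)-4-ethenyl-2-(4-methoxyphenyl)-1,3-dioxolane (acetal epimers) | C=C[C@H]1COC(c2ccc(OC)cc2)O1 | intermediate
12 | 1-[(4R)-2-(4-methoxyphenyl)-1,3-dioxolan-4-yl]ethane-1,2-diol | OCC(O)[C@H]1COC(c2ccc(OC)cc2)O1 | intermediate
13 | (4R)-2-(4-methoxyphenyl)-1,3-dioxolane-4-carbaldehyde | O=C[C@H]1COC(c2ccc(OC)cc2)O1 | intermediate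
14 | (4S)-4-[(1Z)-2-iodoprop-1-en-1-yl]-2-(4-methoxyphenyl)-1,3-dioxolane | C/C(I)=C/[C@H]1COC(c2ccc(OC)cc2)O1 | intermediate
15 | (2S,3Z)-4-iodo-2-[(4-methoxyphenyl)methoxy]pent-3-en-1-ol | C/C(I)=C/[C@@H](CO)OCc1ccc(OC)cc1 | intermediate
16 | (2S,3Z)-4-iodo-2-[(4-methoxyphenyl)methoxy]pent-3-enal | C/C(I)=C/[C@@H](C=O)OCc1ccc(OC)cc1 | intermediate
17 | methyl acrylate (methyl prop-2-enoate) | C=CC(=O)OC | starting material
18 | methyl (4S,5Z)-3-hydroxy-6-iodo-4-[(4-methoxyphenyl)methoxy]-2-methylidenehept-5-enoate (C3 epimers) | C/C(I)=C/[C@@H](C(O)C(=C)C(=O)OC)OCc1ccc(OC)cc1 | intermediate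
19 | methyl (2Z,4R,5Z)-2-(bromomethyl)-6-iodo-4-[(4-methoxyphenyl)methoxy]hepta-2,5-dienoate (East fragment) | COC(=O)/C(CBr)=C/[C@@H](OCc1ccc(OC)cc1)/C=C(/C)I | intermediate
20 | (2S)-2-methylbutanoic acid | CC[C@H](C)C(=O)O | starting material
21 | (2S)-2-methylbutanoic anhydride | CC[C@H](C)C(=O)OC(=O)[C@@H](C)CC | intermediate
22 | allylindium dibromide of 19 (InBr2 in place of bromine) | COC(=O)/C(C[In](Br)Br)=C/[C@@H](OCc1ccc(OC)cc1)/C=C(/C)I | intermediate
23 | methyl (3R,4R,6R,7E)-4-hydroxy-3-[(1R,2Z)-3-iodo-1-[(4-methoxyphenyl)methoxy]but-2-en-1-yl]-9-[(4-methoxyphenyl)methoxy]-6-methyl-2-methylidene-6-(triethylsilyloxy)non-7-enoate | C=C(C(=O)OC)[C@@H]([C@@H](OCc1ccc(OC)cc1)/C=C(/C)I)[C@H](O)C[C@@](C)(O[Si](CC)(CC)CC)/C=C/COCc1ccc(OC)cc1 | intermediate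
24 | methyl (3R,4R,6R,7E)-3-[(1R,2Z)-3-iodo-1-[(4-methoxyphenyl)methoxy]but-2-en-1-yl]-9-[(4-methoxyphenyl)methoxy]-6-methyl-4-{[(2S)-2-methylbutanoyl]oxy}-2-methylidene-6-(triethylsilyloxy)non-7-enoate | C=C(C(=O)OC)[C@@H]([C@@H](OCc1ccc(OC)cc1)/C=C(/C)I)[C@H](OC(=O)[C@@H](C)CC)C[C@@](C)(O[Si](CC)(CC)CC)/C=C/COCc1ccc(OC)cc1 | intermediate
25 | methyl (3S,4R,6R,7E)-9-hydroxy-3-[(1R,2Z)-1-hydroxy-3-iodobut-2-en-1-yl]-6-methyl-4-{[(2S)-2-methylbutanoyl]oxy}-2-methylidene-6-(triethylsilyloxy)non-7-enoate | C=C(C(=O)OC)[C@@H]([C@@H](O)/C=C(/C)I)[C@H](OC(=O)[C@@H](C)CC)C[C@@](C)(O[Si](CC)(CC)CC)/C=C/CO | intermediate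
26 | (1R,3R,4E)-6-hydroxy-1-[(2R,3R)-2-[(1Z)-2-iodoprop-1-en-1-yl]-4-methylidene-5-oxooxolan-3-yl]-3-methyl-3-(triethylsilyloxy)hex-4-en-1-yl (2S)-2-methylbutanoate | C=C1C(=O)O[C@@H](/C=C(/C)I)[C@H]1[C@H](OC(=O)[C@@H](C)CC)C[C@@](C)(O[Si](CC)(CC)CC)/C=C/CO | intermediate
27 | (1R,3R,4E)-1-[(2R,3R)-2-[(1Z)-2-iodoprop-1-en-1-yl]-4-methylidene-5-oxooxolan-3-yl]-3-methyl-6-oxo-3-(triethylsilyloxy)hex-4-en-1-yl (2S)-2-methylbutanoate | C=C1C(=O)O[C@@H](/C=C(/C)I)[C@H]1[C@H](OC(=O)[C@@H](C)CC)C[C@@](C)(O[Si](CC)(CC)CC)/C=C/C=O | intermediate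
28 | alkenylchromium dichloride of 27 (CrCl2 in place of iodine at C4) | C=C1C(=O)O[C@@H](/C=C(/C)[Cr](Cl)Cl)[C@H]1[C@H](OC(=O)[C@@H](C)CC)C[C@@](C)(O[Si](CC)(CC)CC)/C=C/C=O | intermediate
29 | (3aR,4R,6R,7E,10Z,11aS)-9-hydroxy-6,10-dimethyl-3-methylidene-2-oxo-6-(triethylsilyloxy)-2,3,3a,4,5,6,9,11a-octahydrocyclodeca[b]furan-4-yl (2S)-2-methylbutanoate (C9 epimers) | C=C1C(=O)O[C@H]2/C=C(/C)C(O)/C=C/[C@](C)(O[Si](CC)(CC)CC)C[C@@H](OC(=O)[C@@H](C)CC)[C@@H]12 | intermediate
30 | (3aR,4R,6R,7E,10Z,11aS)-6,10-dimethyl-3-methylidene-2,9-dioxo-6-(triethylsilyloxy)-2,3,3a,4,5,6,9,11a-octahydrocyclodeca[b]furan-4-yl (2S)-2-methylbutanoate | C=C1C(=O)O[C@H]2/C=C(/C)C(=O)/C=C/[C@](C)(O[Si](CC)(CC)CC)C[C@@H](OC(=O)[C@@H](C)CC)[C@@H]12 | intermediate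
31 | (3aR,4R,6R,7E,10Z,11aS)-6-hydroxy-6,10-dimethyl-3-methylidene-2,9-dioxo-2,3,3a,4,5,6,9,11a-octahydrocyclodeca[b]furan-4-yl (2S)-2-methylbutanoate | C=C1C(=O)O[C@H]2/C=C(/C)C(=O)/C=C/[C@](C)(O)C[C@@H](OC(=O)[C@@H](C)CC)[C@@H]12 | target

## Step count and risks

Total steps: 22.
Longest linear sequence: 14 (steps 1–7 then 16–22; steps 8–14 then 16–22 is equally long).

**Most likely to fail, with fallbacks**

- **Step 16 (indium union).** The facial selectivity with respect to the C6 ether rests on a conformational and coordination model, not on a close precedent, and could be low. The fallback hands stereocontrol from the substrate to a catalyst. It sets out from 9 and 19: CrCl2 (10 mol%), an enantiopure carbazole bis(oxazoline) ligand, Mn powder and Me3SiCl in THF (catalytic asymmetric Nozaki–Hiyama allylation; chromium alone does not touch the vinyl iodide) give the adduct as its trimethylsilyl ether F1. Brief treatment with aqueous citric acid returns to the route at 23.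

- **Step 20 (ten-membered ring closure).** The lactone-bearing seco compound 27 may be too rigid and give dimers or reduction instead of cyclisation. The fallback closes the carbocycle before the lactone. It sets out from 25, which is isolated after the DDQ stage instead of being lactonised. TEMPO/PhI(OAc)2 oxidises only the primary allylic alcohol to the open-chain hydroxy enal F2. The same CrCl2/NiCl2 cyclisation on this more flexible ester, whose free C6 hydroxyl can bind chromium, gives the macrocyclic diol ester F3. PPTS-catalysed lactonisation then returns to the route at 29.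

- **Step 13 (Baylis–Hillman reaction).** The reaction is slow, and the amine base may epimerise the α-alkoxy β,γ-unsaturated aldehyde 16 at C6. The fallback builds the same adduct by an aldol/elimination sequence at low temperature. It sets out from 16: the lithium enolate of methyl 3-(dimethylamino)propanoate (LiN(i-Pr)2, THF, −78 °C) gives the amino aldol F4. mCPBA at −20 °C converts it into the N-oxide F5, which undergoes Cope elimination on warming and returns to the route at 18.

## Further compounds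

F1 | step 16 | methyl (3S,4R,6R,7E)-3-[(1R,2Z)-3-iodo-1-[(4-methoxyphenyl)methoxy]but-2-en-1-yl]-9-[(4-methoxyphenyl)methoxy]-6-methyl-2-methylidene-6-(triethylsilyloxy)-4-(trimethylsilyloxy)non-7-enoate | C=C(C(=O)OC)[C@@H]([C@@H](OCc1ccc(OC)cc1)/C=C(/C)I)[C@H](O[Si](C)(C)C)C[C@@](C)(O[Si](CC)(CC)CC)/C=C/COCc1ccc(OC)cc1
F2 | step 20 | methyl (3S,4R,6R,7E)-3-[(1R,2Z)-1-hydroxy-3-iodobut-2-en-1-yl]-6-methyl-4-{[(2S)-2-methylbutanoyl]oxy}-2-methylidene-9-oxo-6-(triethylsilyloxy)non-7-enoate | C=C(C(=O)OC)[C@@H]([C@@H](O)/C=C(/C)I)[C@H](OC(=O)[C@@H](C)CC)C[C@@](C)(O[Si](CC)(CC)CC)/C=C/C=O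
F3 | step 20 | methyl 2-[(1S,2S,3Z,6E,8R,10R)-2,5-dihydroxy-4,8-dimethyl-10-{[(2S)-2-methylbutanoyl]oxy}-8-(triethylsilyloxy)cyclodeca-3,6-dien-1-yl]prop-2-enoate (C5 epimers) | COC(=O)C(=C)[C@H]1[C@@H](O)/C=C(/C)C(O)/C=C/[C@](C)(O[Si](CC)(CC)CC)C[C@H]1OC(=O)[C@@H](C)CC
F4 | step 13 | methyl (4S,5Z)-2-[(dimethylamino)methyl]-3-hydroxy-6-iodo-4-[(4-methoxyphenyl)methoxy]hept-5-enoate (C2/C3 epimers) | C/C(I)=C/[C@@H](C(O)C(CN(C)C)C(=O)OC)OCc1ccc(OC)cc1
F5 | step 13 | N-oxide of F4: methyl (4S,5Z)-2-[(dimethyloxidoazaniumyl)methyl]-3-hydroxy-6-iodo-4-[(4-methoxyphenyl)methoxy]hept-5-enoate | C/C(I)=C/[C@@H](C(O)C(C[N+](C)(C)[O-])C(=O)OC)OCc1ccc(OC)cc1
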